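## Retrosynthetic overview

1. Target ⇒ triol by acylation of its only secondary hydroxyl (C4) with phenol-protected vanillic acid; triol ⇒ hydroxy enone by methyl addition at C6.
2. Hydroxy enone ⇒ an acyclic keto-aldehyde acetal plus a three-carbon ketophosphonate; C3–C3a (aldol), C4–C5 (dianion aldol) and C7=C8 (Horner–Wadsworth–Emmons) are all made in one flask.
3. Keto-aldehyde ⇒ ozonolysis of a 4,4-disubstituted cyclohexene, whose quaternary stereocentre (future C8a) comes from a catalytic asymmetric Diels–Alder reaction of methacrolein with 2-isopropylbutadiene.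
4. Ring order: a sacrificial cyclohexene (formed, then cleaved), then the cyclopentane and the cycloheptenone together in the key one-pot step.

Positions are cited with azulene numbering of the final core: C3 isopropyl carbinol, C3a ring-fusion CH, C4 ester carbon, C6 methyl carbinol, C7=C8 alkene, C8a methyl-bearing quaternary carbon.

Assumption: the (S)-series Corey oxazaborolidinium catalyst is taken to give (S)-5; if the facial sense is opposite, the (R)-catalyst is used with no other change.

## Route

Step 1
Reactants: 1 3-methylbut-1-yne; 2 ethene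
Product: 3 2-(propan-2-yl)buta-1,3-diene
Conditions: second-generation Grubbs catalyst (2 mol%), ethene (1 atm), CH2Cl2, 23 °C
Reagents that add atoms: none
Why: Ethene–alkyne enyne cross-metathesis turns a terminal alkyne into the 2-substituted 1,3-diene with full atom economy and creates no stereocentre.

Step 2
Reactants: 3 2-(propan-2-yl)buta-1,3-diene; 4 2-methylprop-2-enal
Product: 5 (S)-1-methyl-4-(propan-2-yl)cyclohex-3-ene-1-carbaldehyde
Conditions: (S)-o-tolyl-CBS-oxazaborolidine (10 mol%), Tf2NH (8 mol%), CH2Cl2, −78 °C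
Reagents that add atoms: none
Why: Catalytic asymmetric Diels–Alder reaction of a 2-substituted acrolein with a 2-alkyl diene gives the 1,4-("para") adduct, the chiral boron Lewis acid shielding one face of s-trans methacrolein so that the quaternary carbon (future C8a) is set as S.

Step 3
Reactants: 5 (S)-1-methyl-4-(propan-2-yl)cyclohex-3-ene-1-carbaldehyde
Product: 6 (S)-4-(dimethoxymethyl)-4-methyl-1-(propan-2-yl)cyclohex-1-ene
Conditions: HC(OMe)3, MeOH, PPTS (cat.), 23 °C
Reagents that add atoms: trimethyl orthoformate, COC(OC)OC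
Why: Acid-catalysed acetalisation with orthoformate as water scavenger masks the neopentyl aldehyde and makes it the bulkiest group on the quaternary carbon, which later controls the ring-fusion geometry, while no stereocentre is touched.

Step 4
Reactants: 6 (S)-4-(dimethoxymethyl)-4-methyl-1-(propan-2-yl)cyclohex-1-ene
Product: 7 (S)-3-(dimethoxymethyl)-3,7-dimethyl-6-oxooctanal
Conditions: O3, CH2Cl2, −78 °C; then PPh3, −78 → 23 °C
Reagents that add atoms: ozone, [O-][O+]=O
Why: Criegee ozonolysis with reductive work-up cleaves the only C=C bond to give the isopropyl ketone and the aldehyde of a 1,6-keto-aldehyde, the acetal and the quaternary centre being inert at −78 °C.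

Step 5
Reactants: 7 (S)-3-(dimethoxymethyl)-3,7-dimethyl-6-oxooctanal; 8 dimethyl (2-oxopropyl)phosphonate
Product: 12 (3R,3aS,4S,8aR)-3,4-dihydroxy-8a-methyl-3-(propan-2-yl)-2,3,3a,4,5,8a-hexahydroazulen-6(1H)-one, via hydroxy aldehyde 9 (not isolated), via ketophosphonate acetal 10 (not isolated), via ketophosphonate aldehyde 11 (not isolated)
Conditions: pyrrolidine (20 mol%), PhCO2H (20 mol%), THF, 23 °C; then 8, LiN(iPr)2, THF, −78 → −20 °C; then 1 M HCl, 23 °C; then K2CO3 (pH 10), 40 °C
Reagents that add atoms: none
Why: Proposed new method: a telescoped formal [4+3] annulation in which enamine catalysis first closes the cyclopentane by a reversible 5-enolexo aldol of the aldehyde onto the isopropyl ketone (thermodynamic isomer with the formyl group cis to the new hydroxyl and to the methyl group, trans to isopropyl and to the bulky acetal, which sets C3 and C3a relative to C8a), the γ-carbon of the β-ketophosphonate dianion then adds to the aldehyde under chelation by the neighbouring lithium alkoxide on the face away from the methyl-bearing quaternary carbon (setting C4 as S), and after acid has freed the neopentyl aldehyde the remaining phosphonate closes the cycloheptenone by intramolecular Horner–Wadsworth–Emmons olefination with the ring enforcing the cis alkene, the closest known reactions being amine-catalysed enolexo aldolisations, γ-additions of β-ketophosphonate dianions and Horner–Wadsworth–Emmons ring closures, each precedented singly but not in one flask.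

Step 6
Reactants: 12 (3R,3aS,4S,8aR)-3,4-dihydroxy-8a-methyl-3-(propan-2-yl)-2,3,3a,4,5,8a-hexahydroazulen-6(1H)-one
Product: 13 (3R,3aS,4S,6S,8aR)-6,8a-dimethyl-3-(propan-2-yl)-1,2,3,3a,4,5,6,8a-octahydroazulene-3,4,6-triol
Conditions: MeLi (4 equiv), THF, −78 °C; then H2O
Reagents that add atoms: methyllithium, [Li]C
Why: 1,2-Addition of the hard organolithium to the cycloheptenone carbonyl is expected on the face opposite the pseudo-axial C8a methyl group (the C4 alkoxide being pseudo-equatorial), which gives the (6S) tertiary allylic alcohol with its hydroxyl cis to that methyl.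

Step 7
Reactants: 13 (3R,3aS,4S,6S,8aR)-6,8a-dimethyl-3-(propan-2-yl)-1,2,3,3a,4,5,6,8a-octahydroazulene-3,4,6-triol; 14 4-(acetyloxy)-3-methoxybenzoic acid
Product: 15 (3R,3aS,4S,6S,8aR)-3,6-dihydroxy-6,8a-dimethyl-3-(propan-2-yl)-1,2,3,3a,4,5,6,8a-octahydroazulen-4-yl 4-(acetyloxy)-3-methoxybenzoate
Conditions: DCC, DMAP (cat.), CH2Cl2, 23 °C
Reagents that add atoms: none
Why: Steglich esterification acylates only the secondary C4 hydroxyl because the two tertiary alcohols do not react with the acylpyridinium intermediate, and the C–O bond at C4 is not broken so its configuration is retained.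

Step 8
Reactants: 15 (3R,3aS,4S,6S,8aR)-3,6-dihydroxy-6,8a-dimethyl-3-(propan-2-yl)-1,2,3,3a,4,5,6,8a-octahydroazulen-4-yl 4-(acetyloxy)-3-methoxybenzoate
Product: 16 (3R,3aS,4S,6S,8aR)-3,6-dihydroxy-6,8a-dimethyl-3-(propan-2-yl)-1,2,3,3a,4,5,6,8a-octahydroazulen-4-yl 4-hydroxy-3-methoxybenzoate (CNP0243386.2)
Conditions: NH3 (7 M in MeOH), 0 °C
Reagents that add atoms: none
Why: Chemoselective aminolysis cleaves the activated phenyl acetate far faster than the hindered benzoate of a secondary alcohol, releasing the free phenol without touching any stereocentre.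

## Compound list

1 | 3-methylbut-1-yne | C#CC(C)C | starting material
2 | ethene | C=C | starting material
3 | 2-(propan-2-yl)buta-1,3-diene | C=CC(=C)C(C)C | intermediate
4 | 2-methylprop-2-enal (methacrolein) | CC(=C)C=O | starting material
5 | (S)-1-methyl-4-(propan-2-yl)cyclohex-3-ene-1-carbaldehyde | O=C[C@@]1(C)CCC(C(C)C)=CC1 | intermediate
6 | (S)-4-(dimethoxymethyl)-4-methyl-1-(propan-2-yl)cyclohex-1-ene | COC(OC)[C@@]1(C)CCC(C(C)C)=CC1 | intermediate
7 | (S)-3-(dimethoxymethyl)-3,7-dimethyl-6-oxooctanal | O=CC[C@@](C)(C(OC)OC)CCC(=O)C(C)C | intermediate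
8 | dimethyl (2-oxopropyl)phosphonate | COP(=O)(OC)CC(C)=O | starting material
9 | (1R,2S,5R)-2-(dimethoxymethyl)-5-hydroxy-2-methyl-5-(propan-2-yl)cyclopentane-1-carbaldehyde | O=C[C@H]1[C@](O)(C(C)C)CC[C@]1(C)C(OC)OC | intermediate
10 | dimethyl {(4S)-4-[(1S,2S,5R)-2-(dimethoxymethyl)-5-hydroxy-2-methyl-5-(propan-2-yl)cyclopentyl]-4-hydroxy-2-oxobutyl}phosphonate | COP(=O)(OC)CC(=O)C[C@H](O)[C@H]1[C@](O)(C(C)C)CC[C@]1(C)C(OC)OC | intermediate
11 | dimethyl {(4S)-4-[(1S,2S,5R)-2-formyl-5-hydroxy-2-methyl-5-(propan-2-yl)cyclopentyl]-4-hydroxy-2-oxobutyl}phosphonate | COP(=O)(OC)CC(=O)C[C@H](O)[C@H]1[C@](O)(C(C)C)CC[C@]1(C)C=O | intermediate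
12 | (3R,3aS,4S,8aR)-3,4-dihydroxy-8a-methyl-3-(propan-2-yl)-2,3,3a,4,5,8a-hexahydroazulen-6(1H)-one | O[C@H]1CC(=O)C=C[C@@]2(C)CC[C@@](O)(C(C)C)[C@H]12 | intermediate
13 | (3R,3aS,4S,6S,8aR)-6,8a-dimethyl-3-(propan-2-yl)-1,2,3,3a,4,5,6,8a-octahydroazulene-3,4,6-triol | O[C@H]1C[C@](C)(O)C=C[C@@]2(C)CC[C@@](O)(C(C)C)[C@H]12 | intermediate
14 | 4-(acetyloxy)-3-methoxybenzoic acid | COc1cc(C(=O)O)ccc1OC(C)=O | starting material
15 | (3R,3aS,4S,6S,8aR)-3,6-dihydroxy-6,8a-dimethyl-3-(propan-2-yl)-1,2,3,3a,4,5,6,8a-octahydroazulen-4-yl 4-(acetyloxy)-3-methoxybenzoate | COc1cc(C(=O)O[C@H]2C[C@](C)(O)C=C[C@@]3(C)CC[C@@](O)(C(C)C)[C@H]23)ccc1OC(C)=O | intermediate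
16 | (3R,3aS,4S,6S,8aR)-3,6-dihydroxy-6,8a-dimethyl-3-(propan-2-yl)-1,2,3,3a,4,5,6,8a-octahydroazulen-4-yl 4-hydroxy-3-methoxybenzoate | COc1cc(C(=O)O[C@H]2C[C@](C)(O)C=C[C@@]3(C)CC[C@@](O)(C(C)C)[C@H]23)ccc1O | target

## Step count and risks

Total step count: 8. Longest linear sequence: 8 steps (1 → 16); 4, 8 and 14 are bought.

The three steps most likely to fail:

Step 5. Four reagent changes in one flask must be survived by a base-sensitive β-hydroxy ketone, and the ring-fusion geometry rests on the acetal being larger than the methyl group during the aldol. The fallback sets out from 7 and stops after the amine-catalysed aldol, so that hydroxy aldehyde 9 is isolated and its configuration checked. The seven-membered ring is then built by an aldol route instead of a phosphonate route: D-proline-catalysed aldol of 9 with acetone gives the β-hydroxy ketone acetal F1, aqueous acid frees the neopentyl aldehyde to give the keto aldehyde F2, and Ba(OH)2-mediated intramolecular aldol condensation of the methyl ketone onto that aldehyde returns to the route at 12.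

Step 6. The facial selectivity of the methyl addition is predicted, not known, and the wrong face would give the C6 epimer. The fallback sets out from 12 and exchanges the roles of carbon and oxygen. Wittig methylenation with Ph3P=CH2 gives the exocyclic diene diol F3. Sterically controlled epoxidation with dimethyldioxirane then puts oxygen on the open face that the methyl nucleophile had used, giving the spiro-epoxide F4. LiEt3BH opens the oxirane at its CH2 group, which returns to the route at 13.

Step 7. The C4 hydroxyl is flanked by the ring fusion and two fully substituted carbons, and the tertiary allylic alcohol at C6 is sensitive to activation. The fallback sets out from 12 and inverts the order of events: Steglich acylation of its single secondary hydroxyl with 14 gives the enone ester F5. MeTi(OiPr)3, which adds to ketones but leaves carboxylic esters and aryl acetates alone, then installs the C6 methyl group at low temperature. This returns to the route at 15, so 13 is bypassed.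

Further compounds

F1 | step 5 | (4S)-4-[(1S,2S,5R)-2-(dimethoxymethyl)-5-hydroxy-2-methyl-5-(propan-2-yl)cyclopentyl]-4-hydroxybutan-2-one | CC(=O)C[C@H](O)[C@H]1[C@](O)(C(C)C)CC[C@]1(C)C(OC)OC
F2 | step 5 | (1S,2S,3R)-3-hydroxy-2-[(1S)-1-hydroxy-3-oxobutyl]-1-methyl-3-(propan-2-yl)cyclopentane-1-carbaldehyde | CC(=O)C[C@H](O)[C@H]1[C@](O)(C(C)C)CC[C@]1(C)C=O
F3 | step 6 | (3R,3aS,4S,8aR)-8a-methyl-6-methylidene-3-(propan-2-yl)-1,2,3,3a,4,5,6,8a-octahydroazulene-3,4-diol | O[C@H]1CC(=C)C=C[C@@]2(C)CC[C@@](O)(C(C)C)[C@H]12
F4 | step 6 | spiro-epoxide of F3 at C6 (oxirane oxygen on the face of the C8a methyl group; 3,4-diol unchanged) | O[C@H]1C[C@@]3(CO3)C=C[C@@]2(C)CC[C@@](O)(C(C)C)[C@H]12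
F5 | step 7 | (3R,3aS,4S,8aR)-3-hydroxy-8a-methyl-6-oxo-3-(propan-2-yl)-1,2,3,3a,4,5,6,8a-octahydroazulen-4-yl 4-(acetyloxy)-3-methoxybenzoate | COc1cc(C(=O)O[C@H]2CC(=O)C=C[C@@]3(C)CC[C@@](O)(C(C)C)[C@H]23)ccc1OC(C)=O
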